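Retrosynthetic overview
- 20 ⇐ 19 ⇐ 17. The C13–C16 end of the side chain comes last, by B-alkyl Suzuki coupling on a C11=C12 vinyl group. The O6 ester, the 6β-OH (α-face hydride on a C6 ketone) and the 7α-O (α-face Rubottom oxidation) are all relayed from the ring fusion of bicyclic dienal 12.
- Key disconnection of 12: C5–C10 and C8=C9 form in one operation. This is a catalytic enantioselective formal [4+2] of the achiral, acyclic trienal 10, followed in the same flask by loss of methanol. Ring A closes first, ring B second.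
- Enabling feature: in ring B the oxygen on C6 lies 1,3 to C8 and 1,4 to C9. C5–C6–C7–C8 is therefore a masked 1,3-diketone (a 1-methoxy-3-silyloxy diene, nucleophilic at C5, with a leaving group on C8). C11, the first side-chain carbon on C9, can be the formyl group that makes C10 electrophilic, and the gem-dimethyl C4 next to C5 favours folding.
- 10 ⇐ 8 + 4 (B-alkyl Suzuki); 8 ⇐ dienone 7 + allyl donor (builds C4); 7 ⇐ methyl 3-methoxycrotonate + isobutenyl Grignard reagent. Iodide 3 (from but-2-yn-1-ol) is used twice: as aldehyde 4 for C9, C10, C11 and C20, and as itself for C13–C16.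

Key step: step 7

Remark: labdane numbering is used for all skeletal atoms; α is the face opposite to the methyl group on C10.
Assumption: the sense of induction in step 7 follows the usual face-shielding model of this catalyst for E-enals.

Step 1
Reactants: 1 but-2-yn-1-ol
Product: 3 (E)-3-iodobut-2-en-1-ol, via zirconated alkenyl alkoxide 2 (not isolated)
Conditions: Cp2Zr(H)Cl (2.2 equiv), THF, 0 °C to rt; I2, −78 to 0 °C; aqueous work-up
Reagents that add atoms: iodine, II
Why: Hydrozirconation–iodination, in which syn addition places zirconium on the methyl-bearing carbon (away from the bulky O-zirconated CH2O group) and iodinolysis with retention should give the E-iodide.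

Step 2
Reactants: 3 (E)-3-iodobut-2-en-1-ol
Product: 4 (E)-3-iodobut-2-enal
Conditions: activated MnO2 (excess), CH2Cl2, rt
Reagents that add atoms: none
Why: Allylic alcohol oxidation with MnO2 is neutral and should leave the vinyl iodide and its geometry untouched.

Step 3
Reactants: 5 methyl (E)-3-methoxybut-2-enoate
Product: 6 (E)-N,3-dimethoxy-N-methylbut-2-enamide
Conditions: MeNH(OMe)·HCl, i-PrMgCl, THF, −20 °C
Reagents that add atoms: N,O-dimethylhydroxylamine hydrochloride, CNOC.Cl
Why: Weinreb aminolysis by the magnesium amide should occur at the acyl carbon faster than at the donor-deactivated β-carbon and keeps the E-enol ether.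

Step 4
Reactants: 6 (E)-N,3-dimethoxy-N-methylbut-2-enamide
Product: 7 (E)-6-methoxy-2-methylhepta-2,5-dien-4-one
Conditions: 2-methylprop-1-enylmagnesium bromide, THF, −78 to 0 °C; aq. NH4Cl
Reagents that add atoms: 2-methylprop-1-enylmagnesium bromide, CC(C)=C[Mg]Br
Why: Weinreb ketone synthesis, in which the chelated tetrahedral intermediate persists until work-up so that the cross-conjugated ketone never meets the Grignard reagent.

Step 5
Reactants: 7 (E)-6-methoxy-2-methylhepta-2,5-dien-4-one
Product: 8 tert-butyl{[(2E,4Z)-2-methoxy-6,6-dimethylnona-2,4,8-trien-4-yl]oxy}dimethylsilane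
Conditions: allyltributylstannane, t-BuMe2SiOTf, 2,6-di-tert-butyl-4-methylpyridine (cat.), CH2Cl2, −78 °C; Et3N quench
Reagents that add atoms: allyltributylstannane, C=CC[Sn](CCCC)(CCCC)CCCC; tert-butyldimethylsilyl triflate, CC(C)(C)[Si](C)(C)OS(=O)(=O)C(F)(F)F
Why: Silyl triflate-promoted conjugate allylation (Hosomi–Sakurai type with an allylstannane), in which O-silylation gives a pentadienyl cation whose methoxy-free terminus is the more electrophilic one, so that allyl transfer there builds the gem-dimethyl quaternary carbon C4 and leaves the regiodefined Z-silyl enol ether derived from the s-cis enone.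

Step 6
Reactants: 8 tert-butyl{[(2E,4Z)-2-methoxy-6,6-dimethylnona-2,4,8-trien-4-yl]oxy}dimethylsilane; 4 (E)-3-iodobut-2-enal
Product: 10 (2E,8Z,10E)-9-(tert-butyldimethylsilyloxy)-11-methoxy-3,7,7-trimethyldodeca-2,8,10-trienal, via B-alkyl-9-BBN adduct 9 (not isolated)
Conditions: 9-BBN (1.1 equiv), THF, 0 °C to rt; then 4, Pd(dppf)Cl2 (5 mol %), AsPh3 (10 mol %), Cs2CO3, DMF/THF/H2O, rt
Reagents that add atoms: none
Why: B-alkyl Suzuki–Miyaura coupling, in which 9-BBN takes the monosubstituted alkene far faster than the hindered enol ether double bonds and the vinyl iodide couples with retention to the E-enal.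

Step 7
Reactants: 10 (2E,8Z,10E)-9-(tert-butyldimethylsilyloxy)-11-methoxy-3,7,7-trimethyldodeca-2,8,10-trienal
Product: 12 6-(tert-butyldimethylsilyloxy)-12,13,14,15,16-pentanorlabda-6,8-dien-11-al (5α-H 10β-Me), via β-methoxy aldehyde cycloadduct 11 (not isolated)
Conditions: (S)-2-{bis[3,5-bis(trifluoromethyl)phenyl][(trimethylsilyl)oxy]methyl}pyrrolidine (20 mol %), 4-nitrobenzoic acid (20 mol %), toluene, −20 °C to rt; then DBU (0.5 equiv), 0 °C
Reagents that add atoms: none
Why: Proposed new method: the amine condenses with the only aldehyde of 10 to an E-iminium ion, C5 of the 1-methoxy-3-silyloxy diene adds to its β-carbon C10 (vinylogous Mukaiyama–Michael addition), the enamine so formed at C9 closes on C8 of the O-silylated β-methoxy enone, and loss of methanol through the enamine (completed by DBU) leaves the C8=C9 enal and frees the catalyst. The closest known reaction types are the amine-catalysed enantioselective type 1 intramolecular Diels–Alder reaction of trienals to decalins, iminium-catalysed additions to β,β-disubstituted enals that build quaternary carbons, and Danishefsky-type diene cycloaddition followed by β-elimination; new is their union on a β,β-disubstituted enal. Ring A closes 6-exo-trig and ring B 6-endo-trig, together a formal [4+2] over a four-carbon tether that is helped by the gem-dimethyl group at C4. C10 is set by the catalyst, whose diaryl(silyloxy)methyl arm covers one face of the s-trans E-iminium ion so that C5 arrives on the face that leaves the methyl group β; C5 follows from a chair-like folding with both unsaturated arms equatorial (trans fusion), and the centres at C8 and C9 are transient. Regiochemistry is secured because both donor groups polarise the diene towards C5 and only the C5–C10/C8–C9 pairing gives six-membered rings, and methanol is lost towards C9 and not C7 because C6 stays masked as its silyl enol ether while H9 is α to the iminium or formyl group.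

Step 8
Reactants: 12 6-(tert-butyldimethylsilyloxy)-12,13,14,15,16-pentanorlabda-6,8-dien-11-al
Product: 14 7α-(tert-butyldimethylsilyloxy)-6-oxo-12,13,14,15,16-pentanorlabd-8-en-11-al, via silyloxy epoxide 13 (not isolated)
Conditions: dimethyldioxirane (1.1 equiv), acetone/CH2Cl2, −78 to 0 °C
Reagents that add atoms: dimethyldioxirane, CC1(C)OO1
Why: Rubottom oxidation, in which the only electron-rich double bond (C6=C7) is epoxidised from the α face because the axial methyl groups on C4 and C10 block the β face, and ring opening with 1,4-silyl shift should give the 7α-silyloxy ketone.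

Step 9
Reactants: 14 7α-(tert-butyldimethylsilyloxy)-6-oxo-12,13,14,15,16-pentanorlabd-8-en-11-al
Product: 15 7α-(tert-butyldimethylsilyloxy)-13,14,15,16-tetranorlabda-8,11-dien-6-one
Conditions: Ph3PCH3Br, KHMDS, THF, 0 °C; then 14, −78 to −20 °C
Reagents that add atoms: methyltriphenylphosphonium bromide, C[P+](c1ccccc1)(c1ccccc1)c1ccccc1.[Br-]
Why: Wittig methylenation should be chemoselective for the aldehyde because the C6 ketone is flanked by C5 and the silyloxy-bearing C7, and H7 is equatorial and poorly aligned for enolisation so that C7 is kept.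

Step 10
Reactants: 15 7α-(tert-butyldimethylsilyloxy)-13,14,15,16-tetranorlabda-8,11-dien-6-one
Product: 16 7α-(tert-butyldimethylsilyloxy)-13,14,15,16-tetranorlabda-8,11-dien-6β-ol
Conditions: NaBH4, MeOH/CH2Cl2, −20 to 0 °C
Reagents that add atoms: none
Why: Borohydride reduction, in which hydride should come from the α face since the two β-axial methyl groups on C4 and C10 close the β face, giving the axial 6β-alcohol as is usual for 6-oxo decalins of this type.

Step 11
Reactants: 16 7α-(tert-butyldimethylsilyloxy)-13,14,15,16-tetranorlabda-8,11-dien-6β-ol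
Product: 17 7α-(tert-butyldimethylsilyloxy)-13,14,15,16-tetranorlabda-8,11-dien-6β-yl 3-methylbutanoate
Conditions: isovaleric anhydride (3 equiv), DMAP (1 equiv), Et3N, CH2Cl2, 40 °C
Reagents that add atoms: isovaleric anhydride, CC(C)CC(=O)OC(=O)CC(C)C
Why: DMAP-catalysed acylation of the only free hydroxyl group installs the isovalerate, and the trans-diaxial O6/O7 arrangement should prevent silyl or acyl migration.

Step 12
Reactants: 17 7α-(tert-butyldimethylsilyloxy)-13,14,15,16-tetranorlabda-8,11-dien-6β-yl 3-methylbutanoate; 3 (E)-3-iodobut-2-en-1-ol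
Product: 19 6β-isovaleroyloxy-7α-(tert-butyldimethylsilyloxy)labda-8,13E-dien-15-ol, via B-alkyl-9-BBN adduct 18 (not isolated)
Conditions: 9-BBN (1.3 equiv), THF, rt; then 3, Pd(dppf)Cl2 (5 mol %), AsPh3 (10 mol %), Cs2CO3, DMF/H2O, rt
Reagents that add atoms: none
Why: B-alkyl Suzuki–Miyaura coupling, in which 9-BBN adds only to the terminal vinyl group (twisted out of conjugation with the tetrasubstituted C8=C9 bond) and coupling with retention sets the 13E alkene.

Step 13
Reactants: 19 6β-isovaleroyloxy-7α-(tert-butyldimethylsilyloxy)labda-8,13E-dien-15-ol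
Product: 20 6β-isovaleroyloxylabda-8,13E-diene-7α,15-diol (CNP0173680.1)
Conditions: HF·pyridine, pyridine, THF, 0 °C to rt
Reagents that add atoms: none
Why: Buffered fluoride desilylation should free the 7α-hydroxyl group without ionising the allylic position or touching the ester.

Compound list
1 | but-2-yn-1-ol | CC#CCO | starting material
2 | zirconated alkenyl alkoxide (C3- and O-bound Cp2ZrCl groups) | C/C(=C\CO[Zr](Cl)(C1C=CC=C1)C1C=CC=C1)[Zr](Cl)(C1C=CC=C1)C1C=CC=C1 | intermediate
3 | (E)-3-iodobut-2-en-1-ol | C/C(I)=C\CO | intermediate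
4 | (E)-3-iodobut-2-enal | C/C(I)=C\C=O | intermediate
5 | methyl (E)-3-methoxybut-2-enoate | COC(=O)/C=C(\C)OC | starting material
6 | (E)-N,3-dimethoxy-N-methylbut-2-enamide | CON(C)C(=O)/C=C(\C)OC | intermediate
7 | (E)-6-methoxy-2-methylhepta-2,5-dien-4-one | CC(C)=CC(=O)/C=C(\C)OC | intermediate
8 | tert-butyl{[(2E,4Z)-2-methoxy-6,6-dimethylnona-2,4,8-trien-4-yl]oxy}dimethylsilane | C=CCC(C)(C)/C=C(\O[Si](C)(C)C(C)(C)C)/C=C(\C)OC | intermediate
9 | B-alkyl-9-BBN adduct of 8 | C1CC2CCCC(C1)B2CCCC(C)(C)/C=C(\O[Si](C)(C)C(C)(C)C)/C=C(\C)OC | intermediate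
10 | (2E,8Z,10E)-9-(tert-butyldimethylsilyloxy)-11-methoxy-3,7,7-trimethyldodeca-2,8,10-trienal | O=C/C=C(\C)CCCC(C)(C)/C=C(\O[Si](C)(C)C(C)(C)C)/C=C(\C)OC | intermediate
11 | 8-methoxy-6-(tert-butyldimethylsilyloxy)-12,13,14,15,16-pentanorlabd-6-en-11-al (C8 and C9 undefined, both erased) | CC1(OC)C(C=O)[C@@]2(C)CCCC(C)(C)[C@@H]2C(O[Si](C)(C)C(C)(C)C)=C1 | intermediate
12 | 6-(tert-butyldimethylsilyloxy)-12,13,14,15,16-pentanorlabda-6,8-dien-11-al | CC1=C(C=O)[C@@]2(C)CCCC(C)(C)[C@@H]2C(O[Si](C)(C)C(C)(C)C)=C1 | intermediate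
13 | 6α,7α-epoxy-6β-(tert-butyldimethylsilyloxy)-12,13,14,15,16-pentanorlabd-8-en-11-al | CC1=C(C=O)[C@@]2(C)CCCC(C)(C)[C@@H]2[C@@]3(O[Si](C)(C)C(C)(C)C)O[C@@H]13 | intermediate
14 | 7α-(tert-butyldimethylsilyloxy)-6-oxo-12,13,14,15,16-pentanorlabd-8-en-11-al | CC1=C(C=O)[C@@]2(C)CCCC(C)(C)[C@@H]2C(=O)[C@H]1O[Si](C)(C)C(C)(C)C | intermediate
15 | 7α-(tert-butyldimethylsilyloxy)-13,14,15,16-tetranorlabda-8,11-dien-6-one | CC1=C(C=C)[C@@]2(C)CCCC(C)(C)[C@@H]2C(=O)[C@H]1O[Si](C)(C)C(C)(C)C | intermediate
16 | 7α-(tert-butyldimethylsilyloxy)-13,14,15,16-tetranorlabda-8,11-dien-6β-ol | CC1=C(C=C)[C@@]2(C)CCCC(C)(C)[C@@H]2[C@H](O)[C@H]1O[Si](C)(C)C(C)(C)C | intermediate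
17 | 7α-(tert-butyldimethylsilyloxy)-13,14,15,16-tetranorlabda-8,11-dien-6β-yl 3-methylbutanoate | CC1=C(C=C)[C@@]2(C)CCCC(C)(C)[C@@H]2[C@H](OC(=O)CC(C)C)[C@H]1O[Si](C)(C)C(C)(C)C | intermediate
18 | B-alkyl-9-BBN adduct of 17 (boron on C12) | CC1=C(CCB3C4CCCC3CCC4)[C@@]2(C)CCCC(C)(C)[C@@H]2[C@H](OC(=O)CC(C)C)[C@H]1O[Si](C)(C)C(C)(C)C | intermediate
19 | 6β-isovaleroyloxy-7α-(tert-butyldimethylsilyloxy)labda-8,13E-dien-15-ol | CC1=C(CC/C(C)=C/CO)[C@@]2(C)CCCC(C)(C)[C@@H]2[C@H](OC(=O)CC(C)C)[C@H]1O[Si](C)(C)C(C)(C)C | intermediate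
20 | 6β-isovaleroyloxylabda-8,13E-diene-7α,15-diol (CNP0173680.1) | CC1=C(CC/C(C)=C/CO)[C@@]2(C)CCCC(C)(C)[C@@H]2[C@H](OC(=O)CC(C)C)[C@H]1O | target

Total step count: 13. Longest linear sequence: 11 (steps 3 to 13).

Steps most likely to fail

Step 7. Three processes threaten this step:
- Iminium formation and bond formation between two heavily substituted carbons may be slow.
- The acid co-catalyst may protodesilylate the diene.
- E/Z isomerisation of the iminium ion through its dienamine may erode the enantiocontrol.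

The fallback is an auxiliary-controlled, Lewis acid-promoted intramolecular Diels–Alder reaction. It sets out from 4 and 8 and comes back at 12. Aldehyde 4 is oxidised (NaClO2, NaH2PO4, 2-methylbut-2-ene) to (E)-3-iodobut-2-enoic acid F1. This acid is esterified (DCC, DMAP) with commercial (−)-8-phenylmenthol to (1R,2S,5R)-8-phenylmenthyl (E)-3-iodobut-2-enoate F2. Hydroboration of 8 to 9 and coupling with F2 under the conditions of step 6 gives the 8-phenylmenthyl trienoate F3. Et2AlCl in CH2Cl2 at −78 to −20 °C, then DBU, should give the bicyclic 8-phenylmenthyl silyloxy dienoate F4. In this cycloaddition the phenyl ring covers one face of the s-trans E-enoate, and the open face leads to the same C10 configuration. DIBAL-H then gives the C11 allylic alcohol F5 and releases the auxiliary, and MnO2 returns 12.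

Step 5. The allyl group may be delivered to the methoxy-bearing terminus or to the carbonyl carbon, and the new dienol ether may be cleaved by adventitious acid. The fallback is a copper-mediated 1,4-addition followed by silyl exchange. It sets out from 7 and comes back at 8. Allylmagnesium bromide, CuBr·SMe2 and Me3SiCl in THF at −78 °C add the allyl group to the more electron-poor, methoxy-free double bond. This gives the trimethylsilyl dienol ether F6. MeLi cleaves it to the regiodefined lithium dienolate F7, which is silylated with t-BuMe2SiOTf to 8.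

Step 10. Facial selectivity may be poor, because the axial 7α-silyloxy group screens part of the α face and its polar effect favours β attack. The fallback is a hydroxyl-directed reduction. It sets out from 15 and comes back at 16. HF·pyridine gives the 7α-hydroxy-13,14,15,16-tetranorlabda-8,11-dien-6-one F8. Me4NBH(OAc)3 in MeCN/AcOH binds to the 7α-hydroxyl group and delivers hydride within the complex on the α face. This gives the 13,14,15,16-tetranorlabda-8,11-diene-6β,7α-diol F9. t-BuMe2SiCl and imidazole then silylate the less hindered allylic 7-hydroxyl group to 16.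

Further compounds
F1 | step 7 | (E)-3-iodobut-2-enoic acid | C/C(I)=C\C(=O)O
F2 | step 7 | (1R,2S,5R)-8-phenylmenthyl (E)-3-iodobut-2-enoate | C[C@@H]1CC[C@H]([C@@H](C1)OC(=O)/C=C(/I)C)C(C)(C)c1ccccc1
F3 | step 7 | (1R,2S,5R)-8-phenylmenthyl (2E,8Z,10E)-9-(tert-butyldimethylsilyloxy)-11-methoxy-3,7,7-trimethyldodeca-2,8,10-trienoate | C[C@@H]1CC[C@H]([C@@H](C1)OC(=O)/C=C(\C)CCCC(C)(C)/C=C(\O[Si](C)(C)C(C)(C)C)/C=C(\C)OC)C(C)(C)c1ccccc1
F4 | step 7 | (1R,2S,5R)-8-phenylmenthyl 6-(tert-butyldimethylsilyloxy)-12,13,14,15,16-pentanorlabda-6,8-dien-11-oate | C[C@@H]1CC[C@H]([C@@H](C1)OC(=O)C1=C(C)C=C(O[Si](C)(C)C(C)(C)C)[C@H]2C(C)(C)CCC[C@]12C)C(C)(C)c1ccccc1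
F5 | step 7 | 6-(tert-butyldimethylsilyloxy)-12,13,14,15,16-pentanorlabda-6,8-dien-11-ol | CC1=C(CO)[C@@]2(C)CCCC(C)(C)[C@@H]2C(O[Si](C)(C)C(C)(C)C)=C1
F6 | step 5 | {[(2E,4Z)-2-methoxy-6,6-dimethylnona-2,4,8-trien-4-yl]oxy}trimethylsilane | C=CCC(C)(C)/C=C(\O[Si](C)(C)C)/C=C(\C)OC
F7 | step 5 | lithium (2E,4Z)-2-methoxy-6,6-dimethylnona-2,4,8-trien-4-olate | [Li+].C=CCC(C)(C)/C=C(\[O-])/C=C(\C)OC
F8 | step 10 | 7α-hydroxy-13,14,15,16-tetranorlabda-8,11-dien-6-one | CC1=C(C=C)[C@@]2(C)CCCC(C)(C)[C@@H]2C(=O)[C@H]1O
F9 | step 10 | 13,14,15,16-tetranorlabda-8,11-diene-6β,7α-diol | CC1=C(C=C)[C@@]2(C)CCCC(C)(C)[C@@H]2[C@H](O)[C@H]1O
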